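All runs are simulated for an exercise; scatter was added.

In south and in north you charge less reagent than starting material, and the candidate steps make one product from one reagent, so hold these two charges against each other before you think of rates.

common to all: starting material 0.020 M; free catalyst 0.11 mM
- grey: reagent 0.0095 M (in portions, 4); temperature 16 °C; run made earlier; portions every 6.0 h
- blue: reagent 0.014 M (in portions, 4); temperature 30 °C; run made earlier; portions every 6.0 h
- south: reagent 0.0190 M (in portions, 4); at 10 °C until 8.0 h, from then on at 35 °C; the portions of reagent follow each other after 6.0 h, the first at the start; time 40 h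
- north: reagent 0.0190 M (in portions, 4); at 35 °C throughout; the portions of reagent follow each other after 4.0 h, the first at the start; time 40 h

| run | time / h | product / % | starting material / % |
|---|---|---|---|
| grey | 5.00 | 13.1 | 66.9 |
| grey | 10.0 | 23.4 | 51.7 |
| grey | 15.0 | 36.4 | 42.1 |
| grey | 20.0 | 46.3 | 30.4 |
| grey | 25.0 | 46.5 | 24.2 |
| grey | 30.0 | 46.2 | 19.0 |
| blue | 1.00 | 12.0 | 75.5 |
| blue | 1.33 | 13.1 | 72.1 |
| blue | 2.00 | 17.0 | 63.4 |
| blue | 4.00 | 17.0 | 50.3 |
| blue | 6.00 | 17.5 | 42.8 |
| blue | 8.00 | 35.5 | 30.7 |
| blue | 12.0 | 34.4 | 22.8 |

(each reading ± 1 percentage point)

- which one finishes higher in amount of product, in percent of the starting material charged ("neither" within 2 percentage points) (south / north / neither)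
- amount of product at the end, in percent of the starting material charged, south
- amount of product at the end, in percent of the starting material charged, north

- candidate steps: starting material + free catalyst -> free catalyst + open intermediate; free catalyst + open intermediate <-> catalyst intermediate; reagent + catalyst intermediate -> free catalyst + product

ceiling = [reagent] charged / [starting material] charged = 0.0190 M / 0.020 M = 95.0 %

This ratio is the product ceiling: the share of the starting material that the charged reagent, here the limiting reagent, can turn into product. The earlier runs agree. Grey has a ceiling of 47.5 % and reads 46.5 % after its last portion. One portion in blue is worth 17.5 %, and blue reads 17.5 % at 6.00 h.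

Is one number enough? No: the starting material must also react in time. Take its loss as first order, so that the integrated rate leaves exp(−kt). Blue, cooler than the warm stage, reads 42.8 % left at 6.00 h:

k = 0.141 h⁻¹

left in south after its warm 32.0 h = exp(−kt) = 1.08 %

That is less than the 5.00 % of the starting material that the ceiling keeps from becoming product, so I expect time not to hold south down. North stays warm longer. My reckoning gives 95.0 % for both.

The forecast says neither, with 94.5 % (90 % to 96 %) for south and 94.5 % (90 % to 96 %) for north, just under my ceiling, holding that “the cold start merely delays it”.

South and north finish at 95.0 % and 95.0 %, so the answer is neither, as forecast.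

    starting material + free catalyst → free catalyst + open intermediate (k = 617 L mol⁻¹ h⁻¹, Ea = 50.0 kJ mol⁻¹)
    free catalyst + open intermediate ⇌ catalyst intermediate (K = 352 L mol⁻¹, k = 2730 L mol⁻¹ h⁻¹, Ea = 55.0 kJ mol⁻¹, ΔH = −10.0 kJ mol⁻¹)
    reagent + catalyst intermediate → free catalyst + product (k = 28600 L mol⁻¹ h⁻¹, Ea = 45.0 kJ mol⁻¹)
    (constants at 10 °C)

Both flasks stand at the ceiling of 95.0 %. A neighbour of south charged with 0.080 M of starting material has a ceiling of 23.8 % and holds 23.8 % product at 40.0 h. South itself, at 40.0 h, keeps 0 % of its reagent, 0.0062 % of its starting material and 4.89 % as open intermediate. Ten times the time adds no product: at 400 h south still holds 95.0 % product and 4.89 % open intermediate, with 0 % starting material.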